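## Analysis of the target

Target 25 is 7-hydroxy-3-[(2R)-1-(2-hydroxy-4-methoxyphenyl)-3,3-bis(4-hydroxyphenyl)-1-oxopropan-2-yl]-4H-chromen-4-one. It is a three-carbon chain: chain C1 is the carbonyl carbon of an aryl ketone on ring A (the 2-hydroxy-4-methoxyphenyl ring), chain C2 carries C3 of a 7-hydroxychromone, and chain C3 carries two identical 4-hydroxyphenyl rings. Because those two aryl groups are the same, chain C2 is the only stereocentre; it is R (ring A carbonyl carbon > chromone C3 > diarylmethyl carbon > H). This centre is the difficulty: its hydrogen is alpha to the ring A ketone and allylic to the chromone C2=C3 bond, so base removes it to give an extended enolate. A second base-triggered loss is built in, since a 4-hydroxyphenyl group on the neighbouring carbon can, as its phenoxide, expel that same enolate through a para-quinone methide. The phenols therefore stay masked until a neutral last step. Other sensitive sites are chromone C2 (a vinylogous ester carbon opened by amines and hydroxide), the reducible C2=C3 bond and the four phenols. The strategy rests on the 1,4 relationship between chromone C4 and the ring A carbonyl carbon, through chromone C3 and the stereocentre. Read as a homoenolate of the ring A ketone, chromone C3 is its beta carbon and the stereocentre its alpha carbon; in the cyclopropanol form of that homoenolate the stereocentre is a ring carbon with no carbonyl beside it and cannot enolise while the C–C bonds are made.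

## Retrosynthetic reasoning

25 is traced to its tetrabenzyl ether 24 by cutting the four benzylic O–C bonds. One neutral hydrogenolysis then ends the route, and the phenols are inert through all organometallic steps. The forward step has to cleave four ethers without reducing chromone C2=C3.

24 is cut at O1–C2 and C2–C3 of the pyranone ring, back to the 2-hydroxyaryl 1,4-diketone 21 and the amide acetal 22. C2 arrives at the right oxidation level, so no dehydrogenation is needed later. Only the single methylene of 21 can condense, via enaminone 23, because the stereocentre is a methine. The ring is closed in acid, since the chromone is the base-sensitive form of the stereocentre.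

21 comes from silyl ether 20 by O–Si cleavage. The oxygen that becomes O1 must be told apart from the three benzylated ones.

20 is cut at C4–C4a and C4–C3 (chromone numbering) into cyclopropanol 13, aryl iodide 18 and carbon monoxide 19. Cutting on either side of the stereocentre instead would need an enolate at or next to it; this cut leaves all four of its bonds alone. The gain is convergence and a centre kept as a cyclopropane carbon through the bond-forming event. The forward reaction must open the ring at the CH2–C(OH) bond, take up 19 before coupling, and form the C–C bond before beta-hydride loss.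

13 is cut at the two ring bonds to its CH2 group, back to the Z silyl enol ether 10 and diiodomethane 11, through silyl ether 12. Methylene transfer is stereospecific, so alkene geometry gives the relative configuration and a chiral ligand the absolute one. Only C2 of 13 matters later, because C1 becomes a carbonyl carbon.

10 is the enol silyl ether of ketone 8 (with 9). 8 is cut at a chain C3–aryl bond to chalcone 5 and aryl bromide 6, via Grignard reagent 7; no stereocentre arises because the incoming aryl group equals the resident one. 5 is the aldol condensation product of 3 and 4, and 3 is the benzyl ether (from 2) of paeonol 1, which supplies ring A complete.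

18 is the silyl ether (from 17) of iodophenol 16, made by iodination of 14 with 15. Buying 14 with one oxygen already benzylated avoids a statistical monoprotection of a symmetrical diol.

## Alternatives that were turned down

Alternative 1: Ring A is disconnected at C1–C2 and C5–C6 to the terminal ynone A2 and the oxygenated diene A3. Forward, a thermal [4+2] cycloaddition joins the nucleophilic diene terminus to the ynone beta carbon, and loss of the acetal methoxy group aromatises the adduct to A1, the tribenzyl ether of 25 with the ring A phenol free.
- For: the reaction type is well precedented, and on this point it is stronger than the chosen key step; the ring A pattern follows from the diene and its phenol needs no protecting group.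
- Against: ring A is available ready-made in 1, so building it adds steps. The stereocentre must already exist in A2, where its hydrogen lies between an ynone carbonyl and chromone C3 and is more acidic than in 25. Making A2 and heating it with a basic ketene acetal put the configuration at risk, and the plan does not say how the centre is set.
- In place of precedent, the chosen route offers a centre created by a stereospecific reaction and kept non-enolisable through the C–C bond formation.

Alternative 2: The chromanone bond C4–C3 is disconnected to aldehyde A5, a salicylaldehyde ether tethered to the beta carbon of an alpha-(diarylmethyl) aryl enone. Forward, a chiral triazolium-derived carbene with an amide base adds the aldehyde carbon as an acyl anion equivalent to the enone beta carbon (intramolecular Stetter reaction), closing the six-membered ring to A4.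
- For: it is catalytic, asymmetric and a well-studied ring closure; on precedent and on forming a ring in the key step it is stronger.
- Against: the catalyst directly controls ring carbon C3, which is flattened again on oxidation to the chromone. The centre that survives in 25 arises by protonation of an enolate after the C–C bond is formed, in the presence of amide base. The alpha-diarylmethyl group makes the acceptor hindered, a poor substrate class. A4 still needs dehydrogenation next to a second enolisable ketone whose alpha carbon is the stereocentre, and A5 with defined alkene geometry is a multistep target.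
- The chosen route reaches the chromone oxidation level directly through 22 and fixes the configuration before any carbonyl stands next to it.

Alternative 3: Ring A is disconnected at C1–C(=O) and C2–O to acid A7 and aryne precursor A8. Forward, fluoride releases 3-chloro-5-methoxybenzyne from A8; the carboxylate oxygen of A7 adds to the aryne carbon remote from chlorine and the aryl anion takes over the acyl group, giving A6.
- For: ketone and free phenol of ring A form in one convergent step; in convergence and protecting-group economy at ring A it is stronger.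
- Against: the alpha hydrogen of A7 is acidified by carboxyl and chromone and sits next to a strongly basic aryl anion. Proton transfer, giving a plain aryl ester and racemisation, competes with acyl transfer through a strained four-membered intermediate. Fluoride and the aryne can attack chromone C2. The chlorine must be removed later by a reduction that needs base. A8 takes several steps, and the origin of enantiopure A7 stays open.
- The chosen route takes ring A from 1 and ties the stereocentre to a stereospecific cyclopropanation.

Key step: step 8

Remark on the chemistry: the sense of induction of the dipeptide ligand on this trisubstituted enol ether is to be established on the first run; the enantiomer of N-Boc-Val-Pro-OMe that gives the (1S,2S) series is used.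

## Route

Step 1
Reactants: 1 paeonol (1-(2-hydroxy-4-methoxyphenyl)ethan-1-one); 2 benzyl bromide
Product: 3 1-[2-(benzyloxy)-4-methoxyphenyl]ethan-1-one
Conditions: K2CO3, DMF, 60 °C
Reagents that add atoms: benzyl bromide, BrCc1ccccc1
Why: Williamson ether synthesis; the chelated phenol of 1 is the only acidic site, and its benzyl ether keeps it out of the later organometallic steps.

Step 2
Reactants: 3 1-[2-(benzyloxy)-4-methoxyphenyl]ethan-1-one; 4 4-(benzyloxy)benzaldehyde
Product: 5 (2E)-1-[2-(benzyloxy)-4-methoxyphenyl]-3-[4-(benzyloxy)phenyl]prop-2-en-1-one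
Conditions: KOH, EtOH/THF, rt
Reagents that add atoms: 4-(benzyloxy)benzaldehyde, O=Cc1ccc(OCc2ccccc2)cc1
Why: Claisen–Schmidt condensation; 4 cannot enolise, the methyl ketone of 3 is the only enolisable partner, and dehydration of the aldol should give the conjugated E alkene.

Step 3
Reactants: 5 (2E)-1-[2-(benzyloxy)-4-methoxyphenyl]-3-[4-(benzyloxy)phenyl]prop-2-en-1-one; 6 1-(benzyloxy)-4-bromobenzene
Product: 8 1-[2-(benzyloxy)-4-methoxyphenyl]-3,3-bis[4-(benzyloxy)phenyl]propan-1-one, via [4-(benzyloxy)phenyl]magnesium bromide 7 (not isolated)
Conditions: 6, Mg, THF, reflux; then CuBr·SMe2 (10 mol %), 5, THF, −20 → 0 °C; 1 M HCl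
Reagents that add atoms: 1-(benzyloxy)-4-bromobenzene (as its Grignard reagent), Brc1ccc(OCc2ccccc2)cc1
Why: Copper-catalysed conjugate addition of an aryl Grignard reagent to a chalcone, a reliable 1,4-addition; the new aryl group is identical to the one already on that carbon, so no stereocentre is formed.

Step 4
Reactants: 8 1-[2-(benzyloxy)-4-methoxyphenyl]-3,3-bis[4-(benzyloxy)phenyl]propan-1-one; 9 trimethylsilyl trifluoromethanesulfonate
Product: 10 {[(1Z)-1-[2-(benzyloxy)-4-methoxyphenyl]-3,3-bis[4-(benzyloxy)phenyl]prop-1-en-1-yl]oxy}trimethylsilane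
Conditions: TMSOTf, Et3N, CH2Cl2, 0 °C
Reagents that add atoms: trimethylsilyl trifluoromethanesulfonate, C[Si](C)(C)OS(=O)(=O)C(F)(F)F
Why: Soft enolisation with a silyl triflate and a tertiary amine; 8 has one enolisable position, and the Z isomer (silyloxy cis, aryl trans to the diarylmethyl group) avoids allylic 1,3-strain and should prevail.

Step 5
Reactants: 10 {[(1Z)-1-[2-(benzyloxy)-4-methoxyphenyl]-3,3-bis[4-(benzyloxy)phenyl]prop-1-en-1-yl]oxy}trimethylsilane; 11 diiodomethane
Product: 13 (1S,2S)-1-[2-(benzyloxy)-4-methoxyphenyl]-2-{bis[4-(benzyloxy)phenyl]methyl}cyclopropan-1-ol (hydroxyl cis to the diarylmethyl group), via cyclopropyl trimethylsilyl ether 12 (not isolated)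
Conditions: Et2Zn, CH2I2, N-Boc-Val-Pro-OMe (25 mol %; L,L or D,D series, whichever gives 1S,2S), CH2Cl2, −40 → −20 °C; aq. work-up; then K2CO3 (cat.), MeOH/THF, 0 °C
Reagents that add atoms: diiodomethane, ICI
Why: Enantioselective Simmons–Smith cyclopropanation of a silyl enol ether by a dipeptide-ligated iodomethylzinc carbenoid, then methanolysis of the silyl ether. Methylene transfer is stereospecific, so the Z alkene places the hydroxyl cis to the diarylmethyl group, and the ligand selects the alkene face, which sets C1 and C2 together as (1S,2S).

Step 6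
Reactants: 14 3-(benzyloxy)phenol; 15 iodine
Product: 16 5-(benzyloxy)-2-iodophenol
Conditions: I2, NaHCO3, THF/H2O, 0 °C
Reagents that add atoms: iodine, II
Why: Electrophilic aromatic iodination of the phenoxide, expected mainly at the position ortho to the hydroxyl and para to the benzyloxy group; the isomer iodinated para to the hydroxyl is the likely minor product and is removed by chromatography.

Step 7
Reactants: 16 5-(benzyloxy)-2-iodophenol; 17 tert-butyldimethylsilyl chloride
Product: 18 [5-(benzyloxy)-2-iodophenoxy](tert-butyl)dimethylsilane
Conditions: TBSCl, imidazole, DMF, rt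
Reagents that add atoms: tert-butyldimethylsilyl chloride, CC(C)(C)[Si](C)(C)Cl
Why: Silylation of a phenol; it masks the future O1 with a group that fluoride removes beside benzyl ethers and keeps a free phenol out of the palladium step.

Step 8
Reactants: 13 (1S,2S)-1-[2-(benzyloxy)-4-methoxyphenyl]-2-{bis[4-(benzyloxy)phenyl]methyl}cyclopropan-1-ol; 18 [5-(benzyloxy)-2-iodophenoxy](tert-butyl)dimethylsilane; 19 carbon monoxide
Product: 20 (2S)-2-{bis[4-(benzyloxy)phenyl]methyl}-1-[2-(benzyloxy)-4-methoxyphenyl]-4-[4-(benzyloxy)-2-(tert-butyldimethylsilyloxy)phenyl]butane-1,4-dione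
Conditions: Pd(PPh3)4 (5 mol %), CO (1 atm), K2CO3, toluene, 80 °C
Reagents that add atoms: carbon monoxide, [C-]#[O+]
Why: Proposed new method: oxidative addition of 18 to zerovalent palladium and insertion of 19 should give an aroylpalladium iodide, whose iodide is exchanged, with carbonate, for the alkoxide of 13. Beta-carbon elimination then cleaves the CH2–C(OH) ring bond to a ketone-chelated primary alkylpalladium (a palladium homoenolate), and acyl–alkyl reductive elimination forms the second C–C bond and returns zerovalent palladium. The closest known reaction types are the palladium-catalysed acylation of cyclopropanol-derived homoenolates with acid chlorides to 1,4-diketones and the ring-opening arylation of cyclopropanols with aryl halides; here the acyl partner is made in the flask from an aryl iodide and CO. No ring is closed and no stereocentre is made: C2 of 13 keeps all four bonds and becomes the carbon alpha to the ring A ketone with unchanged geometry, the descriptor remaining S. Cleavage of the CH2–C(OH) bond and not of the other C–C(OH) bond is needed; the primary alkylpalladium it gives is less hindered than the alternative beside the diarylmethyl group. CO uptake must precede C–C coupling, which the CO atmosphere should secure, and insertion at either the aryl or the alkyl ligand leads to the same product. Reductive elimination must outrun beta-hydride elimination, which would remove the hydrogen of the stereocentre; chelation by the ketone and saturation by CO leave no free cis site for it. O-acylation of the alkoxide is disfavoured because it is tertiary and hindered, whereas ring opening releases strain, and solid carbonate in toluene should be too weak to enolise the hindered product.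

Step 9
Reactants: 20 (2S)-2-{bis[4-(benzyloxy)phenyl]methyl}-1-[2-(benzyloxy)-4-methoxyphenyl]-4-[4-(benzyloxy)-2-(tert-butyldimethylsilyloxy)phenyl]butane-1,4-dione
Product: 21 (2S)-2-{bis[4-(benzyloxy)phenyl]methyl}-1-[2-(benzyloxy)-4-methoxyphenyl]-4-[4-(benzyloxy)-2-hydroxyphenyl]butane-1,4-dione
Conditions: TBAF, AcOH, THF, 0 °C
Reagents that add atoms: none
Why: Fluoride desilylation of an aryl silyl ether, buffered with acetic acid so that the stereocentre alpha to the ring A ketone does not meet a base; benzyl ethers are untouched.

Step 10
Reactants: 21 (2S)-2-{bis[4-(benzyloxy)phenyl]methyl}-1-[2-(benzyloxy)-4-methoxyphenyl]-4-[4-(benzyloxy)-2-hydroxyphenyl]butane-1,4-dione; 22 N,N-dimethylformamide dimethyl acetal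
Product: 24 7-(benzyloxy)-3-[(2R)-1-[2-(benzyloxy)-4-methoxyphenyl]-3,3-bis[4-(benzyloxy)phenyl]-1-oxopropan-2-yl]-4H-chromen-4-one, via enaminone 23 (not isolated)
Conditions: Me2NCH(OMe)2, toluene, 80 °C; then AcOH, 40 °C
Reagents that add atoms: N,N-dimethylformamide dimethyl acetal, COC(OC)N(C)C
Why: Condensation of an amide acetal with the only methylene (the stereocentre is a methine and cannot form an enaminone), then acid-promoted addition of the ortho phenol to the enaminone and loss of the amine, the usual chromone synthesis from a 2-hydroxyaryl ketone. The ring is closed in acid because the chromone is the base-sensitive form of the stereocentre; the descriptor becomes R by priority change only.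

Step 11
Reactants: 24 7-(benzyloxy)-3-[(2R)-1-[2-(benzyloxy)-4-methoxyphenyl]-3,3-bis[4-(benzyloxy)phenyl]-1-oxopropan-2-yl]-4H-chromen-4-one
Product: 25 7-hydroxy-3-[(2R)-1-(2-hydroxy-4-methoxyphenyl)-3,3-bis(4-hydroxyphenyl)-1-oxopropan-2-yl]-4H-chromen-4-one
Conditions: H2 (1 atm), 10% Pd/C, EtOAc/MeOH, rt
Reagents that add atoms: none
Why: Hydrogenolysis of four aryl benzyl ethers under neutral conditions; the trisubstituted chromone C2=C3 bond and the hindered ketone should react more slowly, and the free phenols never meet base.

## Compound list

1 | paeonol, 1-(2-hydroxy-4-methoxyphenyl)ethan-1-one | CC(=O)c1ccc(OC)cc1O | starting material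
2 | benzyl bromide | BrCc1ccccc1 | starting material
3 | 1-[2-(benzyloxy)-4-methoxyphenyl]ethan-1-one | CC(=O)c1ccc(OC)cc1OCc1ccccc1 | intermediate
4 | 4-(benzyloxy)benzaldehyde | O=Cc1ccc(OCc2ccccc2)cc1 | starting material
5 | (2E)-1-[2-(benzyloxy)-4-methoxyphenyl]-3-[4-(benzyloxy)phenyl]prop-2-en-1-one | COc1ccc(C(=O)/C=C/c2ccc(OCc3ccccc3)cc2)c(OCc2ccccc2)c1 | intermediate
6 | 1-(benzyloxy)-4-bromobenzene | Brc1ccc(OCc2ccccc2)cc1 | starting material
7 | [4-(benzyloxy)phenyl]magnesium bromide | Br[Mg]c1ccc(OCc2ccccc2)cc1 | intermediate (not isolated)
8 | 1-[2-(benzyloxy)-4-methoxyphenyl]-3,3-bis[4-(benzyloxy)phenyl]propan-1-one | COc1ccc(C(=O)CC(c2ccc(OCc3ccccc3)cc2)c2ccc(OCc3ccccc3)cc2)c(OCc2ccccc2)c1 | intermediate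
9 | trimethylsilyl trifluoromethanesulfonate | C[Si](C)(C)OS(=O)(=O)C(F)(F)F | starting material
10 | {[(1Z)-1-[2-(benzyloxy)-4-methoxyphenyl]-3,3-bis[4-(benzyloxy)phenyl]prop-1-en-1-yl]oxy}trimethylsilane | COc1ccc(/C(O[Si](C)(C)C)=C/C(c2ccc(OCc3ccccc3)cc2)c2ccc(OCc3ccccc3)cc2)c(OCc2ccccc2)c1 | intermediate
11 | diiodomethane | ICI | starting material
12 | {[(1S,2S)-1-[2-(benzyloxy)-4-methoxyphenyl]-2-{bis[4-(benzyloxy)phenyl]methyl}cyclopropyl]oxy}trimethylsilane | C[Si](C)(C)O[C@@]1(c2ccc(OC)cc2OCc2ccccc2)C[C@H]1C(c1ccc(OCc2ccccc2)cc1)c1ccc(OCc2ccccc2)cc1 | intermediate (not isolated)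
13 | (1S,2S)-1-[2-(benzyloxy)-4-methoxyphenyl]-2-{bis[4-(benzyloxy)phenyl]methyl}cyclopropan-1-ol, hydroxyl cis to the diarylmethyl group | O[C@@]1(c2ccc(OC)cc2OCc2ccccc2)C[C@H]1C(c1ccc(OCc2ccccc2)cc1)c1ccc(OCc2ccccc2)cc1 | intermediate
14 | 3-(benzyloxy)phenol | Oc1cccc(OCc2ccccc2)c1 | starting material
15 | iodine | II | starting material
16 | 5-(benzyloxy)-2-iodophenol | Oc1cc(OCc2ccccc2)ccc1I | intermediate
17 | tert-butyldimethylsilyl chloride | CC(C)(C)[Si](C)(C)Cl | starting material
18 | [5-(benzyloxy)-2-iodophenoxy](tert-butyl)dimethylsilane | Ic1ccc(OCc2ccccc2)cc1O[Si](C)(C)C(C)(C)C | intermediate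
19 | carbon monoxide | [C-]#[O+] | starting material
20 | (2S)-2-{bis[4-(benzyloxy)phenyl]methyl}-1-[2-(benzyloxy)-4-methoxyphenyl]-4-[4-(benzyloxy)-2-(tert-butyldimethylsilyloxy)phenyl]butane-1,4-dione | COc1ccc(C(=O)[C@@H](CC(=O)c2ccc(OCc3ccccc3)cc2O[Si](C)(C)C(C)(C)C)C(c2ccc(OCc3ccccc3)cc2)c2ccc(OCc3ccccc3)cc2)c(OCc2ccccc2)c1 | intermediate
21 | (2S)-2-{bis[4-(benzyloxy)phenyl]methyl}-1-[2-(benzyloxy)-4-methoxyphenyl]-4-[4-(benzyloxy)-2-hydroxyphenyl]butane-1,4-dione | COc1ccc(C(=O)[C@@H](CC(=O)c2ccc(OCc3ccccc3)cc2O)C(c2ccc(OCc3ccccc3)cc2)c2ccc(OCc3ccccc3)cc2)c(OCc2ccccc2)c1 | intermediate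
22 | N,N-dimethylformamide dimethyl acetal | COC(OC)N(C)C | starting material
23 | (2R,3E)-2-{bis[4-(benzyloxy)phenyl]methyl}-3-[4-(benzyloxy)-2-hydroxybenzoyl]-1-[2-(benzyloxy)-4-methoxyphenyl]-4-(dimethylamino)but-3-en-1-one | COc1ccc(C(=O)[C@@H](C(=C/N(C)C)\C(=O)c2ccc(OCc3ccccc3)cc2O)C(c2ccc(OCc3ccccc3)cc2)c2ccc(OCc3ccccc3)cc2)c(OCc2ccccc2)c1 | intermediate (not isolated)
24 | 7-(benzyloxy)-3-[(2R)-1-[2-(benzyloxy)-4-methoxyphenyl]-3,3-bis[4-(benzyloxy)phenyl]-1-oxopropan-2-yl]-4H-chromen-4-one | COc1ccc(C(=O)[C@@H](c2coc3cc(OCc4ccccc4)ccc3c2=O)C(c2ccc(OCc3ccccc3)cc2)c2ccc(OCc3ccccc3)cc2)c(OCc2ccccc2)c1 | intermediate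
25 | 7-hydroxy-3-[(2R)-1-(2-hydroxy-4-methoxyphenyl)-3,3-bis(4-hydroxyphenyl)-1-oxopropan-2-yl]-4H-chromen-4-one | COc1ccc(C(=O)[C@@H](c2coc3cc(O)ccc3c2=O)C(c2ccc(O)cc2)c2ccc(O)cc2)c(O)c1 | target

## Step count and least certain steps

Total: 11 steps. Longest linear sequence: 9 steps (steps 1 to 5, then 8 to 11); steps 6 and 7 form the short branch to 18.

Step 8 (key step). Several processes can divert it:
- O-acylation of the cyclopropanol by the aroylpalladium species instead of ring opening.
- Coupling before CO uptake, giving the CO-free aryl ketone.
- Beta-hydride elimination from the palladium homoenolate, which takes the hydrogen of the stereocentre and ends in loss of configuration.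
- Base-induced ring opening of 13 before it reaches palladium.

All four stem from the need for three partners to meet in the right order on one metal centre. The fallback uses the known palladium-catalysed acylation of cyclopropanols with a preformed acid chloride; it sets out from 13 and returns at 20. Commercial 4-(benzyloxy)-2-hydroxybenzoic acid F1 is silylated on both oxygens (TBSCl, imidazole, DMF) to tert-butyldimethylsilyl 4-(benzyloxy)-2-[(tert-butyldimethylsilyl)oxy]benzoate F2. Oxalyl chloride with catalytic DMF in CH2Cl2 turns the silyl ester, under neutral conditions that spare the aryl silyl ether, into 4-(benzyloxy)-2-[(tert-butyldimethylsilyl)oxy]benzoyl chloride F3. Cyclopropanol 13 is converted with Et2Zn into its zinc alkoxide and coupled with F3 under Pd(PPh3)4 catalysis in THF to give 20, which goes on to step 9. The ring opens at the same bond and the stereocentre is again untouched.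

Step 5. Facial selectivity may be poor, because the alkene is trisubstituted and carries a bulky diarylmethyl group next to the reacting carbon. Methylene transfer may also be slow enough for zinc iodide to hydrolyse the enol ether. The fallback sets out from 10 and returns at 13. Cyclopropanation without ligand (Et2Zn, CH2I2, CH2Cl2, 0 °C) is still stereospecific and gives 12 together with its enantiomer {[(1R,2R)-1-[2-(benzyloxy)-4-methoxyphenyl]-2-{bis[4-(benzyloxy)phenyl]methyl}cyclopropyl]oxy}trimethylsilane F4. Methanolysis gives 13 together with (1R,2R)-1-[2-(benzyloxy)-4-methoxyphenyl]-2-{bis[4-(benzyloxy)phenyl]methyl}cyclopropan-1-ol F5. The two cyclopropanols are separated by preparative chromatography on a chiral stationary phase, and 13 goes on to step 8. Half the material is lost, but nothing depends on asymmetric induction.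

Step 10. Condensation at the methylene may be slow, because it is flanked by a fully substituted carbon. On prolonged heating the chromone may form in the basic medium and epimerise, or the phenol may be O-methylated by the acetal. The fallback sets out from 21 and returns at 24. A Lewis-acid-promoted Vilsmeier formylation and cyclisation (BF3·OEt2, DMF, MsCl, 50–70 °C) should convert 21 directly into 24 in an acidic medium, so that no amine base meets the product.

Step 11. Over-reduction of the chromone C2=C3 bond or of the aryl ketone may set in before all four ethers are cleaved, since the last benzyl groups of a poorly soluble polyphenol come off slowly. The fallback sets out from 24 and returns at 25. BCl3 with pentamethylbenzene as cation scavenger in CH2Cl2 at −78 °C, quenched cold with methanol, cleaves the benzyl ethers by Lewis-acid dealkylation without any reducing agent. The methyl ether para to the ketone on ring A is expected to survive at this temperature.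

## Further compounds

F1 | step 8 | 4-(benzyloxy)-2-hydroxybenzoic acid | OC(=O)c1ccc(OCc2ccccc2)cc1O
F2 | step 8 | tert-butyldimethylsilyl 4-(benzyloxy)-2-[(tert-butyldimethylsilyl)oxy]benzoate | CC(C)(C)[Si](C)(C)OC(=O)c1ccc(OCc2ccccc2)cc1O[Si](C)(C)C(C)(C)C
F3 | step 8 | 4-(benzyloxy)-2-[(tert-butyldimethylsilyl)oxy]benzoyl chloride | ClC(=O)c1ccc(OCc2ccccc2)cc1O[Si](C)(C)C(C)(C)C
F4 | step 5 | {[(1R,2R)-1-[2-(benzyloxy)-4-methoxyphenyl]-2-{bis[4-(benzyloxy)phenyl]methyl}cyclopropyl]oxy}trimethylsilane | C[Si](C)(C)O[C@]1(c2ccc(OC)cc2OCc2ccccc2)C[C@@H]1C(c1ccc(OCc2ccccc2)cc1)c1ccc(OCc2ccccc2)cc1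
F5 | step 5 | (1R,2R)-1-[2-(benzyloxy)-4-methoxyphenyl]-2-{bis[4-(benzyloxy)phenyl]methyl}cyclopropan-1-ol | O[C@]1(c2ccc(OC)cc2OCc2ccccc2)C[C@@H]1C(c1ccc(OCc2ccccc2)cc1)c1ccc(OCc2ccccc2)cc1
F0 | step 10 | none | none
F0 | step 11 | none | none
A1 | alternative 1 | 7-(benzyloxy)-3-[(2R)-3,3-bis[4-(benzyloxy)phenyl]-1-(2-hydroxy-4-methoxyphenyl)-1-oxopropan-2-yl]-4H-chromen-4-one | COc1ccc(C(=O)[C@@H](c2coc3cc(OCc4ccccc4)ccc3c2=O)C(c2ccc(OCc3ccccc3)cc2)c2ccc(OCc3ccccc3)cc2)c(O)c1
A2 | alternative 1 | (4R)-4-[7-(benzyloxy)-4-oxo-4H-chromen-3-yl]-5,5-bis[4-(benzyloxy)phenyl]pent-1-yn-3-one | C#CC(=O)[C@@H](c1coc2cc(OCc3ccccc3)ccc2c1=O)C(c1ccc(OCc2ccccc2)cc1)c1ccc(OCc2ccccc2)cc1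
A3 | alternative 1 | (1E)-1,3-dimethoxy-1-(trimethylsilyloxy)buta-1,3-diene | C=C(OC)/C=C(\OC)O[Si](C)(C)C
A4 | alternative 2 | (3S)-7-(benzyloxy)-3-[(2R)-1-[2-(benzyloxy)-4-methoxyphenyl]-3,3-bis[4-(benzyloxy)phenyl]-1-oxopropan-2-yl]-2,3-dihydro-4H-chromen-4-one | COc1ccc(C(=O)[C@@H]([C@H]2COc3cc(OCc4ccccc4)ccc3C2=O)C(c2ccc(OCc3ccccc3)cc2)c2ccc(OCc3ccccc3)cc2)c(OCc2ccccc2)c1
A5 | alternative 2 | 4-(benzyloxy)-2-{[(2E)-4-[2-(benzyloxy)-4-methoxyphenyl]-3-{bis[4-(benzyloxy)phenyl]methyl}-4-oxobut-2-en-1-yl]oxy}benzaldehyde | O=Cc1ccc(OCc2ccccc2)cc1OC/C=C(/C(=O)c1ccc(OC)cc1OCc1ccccc1)C(c1ccc(OCc2ccccc2)cc1)c1ccc(OCc2ccccc2)cc1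
A6 | alternative 3 | 7-(benzyloxy)-3-[(2R)-3,3-bis[4-(benzyloxy)phenyl]-1-(2-chloro-6-hydroxy-4-methoxyphenyl)-1-oxopropan-2-yl]-4H-chromen-4-one | COc1cc(Cl)c(C(=O)[C@@H](c2coc3cc(OCc4ccccc4)ccc3c2=O)C(c2ccc(OCc3ccccc3)cc2)c2ccc(OCc3ccccc3)cc2)c(O)c1
A7 | alternative 3 | (2R)-2-[7-(benzyloxy)-4-oxo-4H-chromen-3-yl]-3,3-bis[4-(benzyloxy)phenyl]propanoic acid | OC(=O)[C@@H](c1coc2cc(OCc3ccccc3)ccc2c1=O)C(c1ccc(OCc2ccccc2)cc1)c1ccc(OCc2ccccc2)cc1
A8 | alternative 3 | 2-chloro-4-methoxy-6-(trimethylsilyl)phenyl trifluoromethanesulfonate | COc1cc(Cl)c(OS(=O)(=O)C(F)(F)F)c([Si](C)(C)C)c1
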